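## Retrosynthetic overview
1. Target ⇒ 2 × suberosenone. The α′-enolate of one unit adds to the exo-methylene enone of the other (Michael addition, the presumed biogenetic dimerisation; no ring is formed).
2. Suberosenone ⇒ α-terrecyclene by allylic oxygenation, which mirrors the late oxidase step.
3. α-Terrecyclene ⇒ one cation cascade from a cyclobutyl carbinol: caryophyllenyl-type cyclobutylcarbinyl → presilphiperfolanyl → silphinyl → terrecyclenyl cation.
4. Carbinol ⇒ MeLi plus the strained trans-fused [2+2] adduct of isobutene with a bicyclic enone. This supplies the gem-dimethylcyclobutane of the caryophyllane stage.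
5. Ring order: six-ring (bought; Me/alkyl pair set by conjugate addition/allylation) → five-ring (acyloin closure) → four-ring ([2+2]) → cascade (4→5 expansion, then bicyclo[3.2.1]octane plus cyclopentene).

Assumption: the drawn antipode is (S) at the bridgehead CH next to CMe2, opposite to what commercial (−)-β-caryophyllene (1R,9S) would deliver, so the caryophyllane-type cyclobutane is built de novo.

## Route

Step 1
Reactants: 1 cyclohex-2-en-1-one; 2 dimethylzinc; 3 allyl acetate
Product: 5 (2R,3S)-2-allyl-3-methylcyclohexan-1-one (trans), via zinc enolate 4 (not isolated)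
Conditions: Cu(OTf)2 (1 mol %), (S,R,R)-BINOL/bis(1-phenylethyl)amine phosphoramidite (2 mol %, the antipode that gives 3S), Me2Zn, toluene, −30 °C; then allyl acetate, Pd(PPh3)4 (2 mol %), 0 °C; aq NH4Cl
Reagents that add atoms: dimethylzinc C[Zn]C; allyl acetate C=CCOC(C)=O
Why: Cu-catalysed asymmetric conjugate addition sets the methyl carbon (S) under ligand control, and Tsuji–Trost allylation of the zinc enolate occurs anti to the new methyl, giving the trans-2,3 pair.

Step 2
Reactants: 5 (2R,3S)-2-allyl-3-methylcyclohexan-1-one
Product: 6 3-[(1R,2S)-2-methyl-6-oxocyclohexyl]propanal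
Conditions: PdCl2(PhCN)2 (12 mol %), CuCl2·2H2O (12 mol %), AgNO2 (6 mol %), O2 (1 atm), t-BuOH/MeNO2 15:1, rt
Reagents that add atoms: dioxygen O=O
Why: The nitrite-modified, aldehyde-selective (anti-Markovnikov) Wacker oxidation converts the terminal alkene into the aldehyde under near-neutral conditions that leave the ketone and the already thermodynamic trans pair untouched.

Step 3
Reactants: 6 3-[(1R,2S)-2-methyl-6-oxocyclohexyl]propanal
Product: 7 (3aR,4S,7aR)-7a-hydroxy-4-methyloctahydro-1H-inden-1-one (cis-fused ketol, OH syn to H-3a)
Conditions: 3-benzyl-5-(2-hydroxyethyl)-4-methylthiazolium chloride (15 mol %), DBU (15 mol %), t-BuOH, 40 °C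
Reagents that add atoms: none
Why: In this NHC-catalysed intramolecular crossed aldehyde–ketone benzoin (acyloin) reaction the acyl-anion equivalent adds 5-exo to the ketone, and the three-atom tether enforces the cis-hydrindane, which puts OH syn to H-3a.

Step 4
Reactants: 7 cis-fused ketol
Product: 9 (3aR,4S)-4-methyl-2,3,3a,4,5,6-hexahydro-1H-inden-1-one, via chlorosulfite 8 (not isolated)
Conditions: SOCl2, pyridine, CH2Cl2, −20 → 0 °C; use promptly
Reagents that add atoms: none
Why: In this E2 dehydration only the ring CH2 (C-7) offers an H antiperiplanar to the C–O bond (H-3a is syn to it) and the neighbouring carbonyl suppresses E1, so the alkene forms away from the ring-fusion stereocentre and gives the required, less stable enone.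

Step 5
Reactants: 9 (3aR,4S)-4-methyl-2,3,3a,4,5,6-hexahydro-1H-inden-1-one; 10 isobutene
Product: 11 isobutene photoadduct ketone (hydrindan-1-one numbering: cyclobutane CH2 on quaternary C-7a syn to H-3a, CMe2 on C-7; 6/4 trans-fused, 6/5 cis-fused)
Conditions: hν (λ > 300 nm, Pyrex), isobutene (20 equiv), CH2Cl2, −70 °C
Reagents that add atoms: isobutene C=C(C)C
Why: In this enone–alkene [2+2] photocycloaddition the twisted triplet should behave as in cyclohexenone/isobutene and give the head-to-tail, trans-6/4 adduct, which cannot epimerise because the α-carbon is quaternary, while CH2 bonds to that carbon on the H-3a face (cis-hydrindanone) and so fixes both new stereocentres.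

Step 6
Reactants: 11 isobutene photoadduct ketone; 12 methyllithium
Product: 13 tertiary cyclobutyl carbinol (1-methyl-1-ol of 11, Me syn to the cyclobutane CH2)
Conditions: MeLi, Et2O, −78 → 0 °C; aq NH4Cl
Reagents that add atoms: methyllithium [Li]C
Why: In this 1,2-addition the small nucleophile enters from the open face (the side of the equatorial cyclobutane CH2, away from the cyclohexane axial hydrogens), which places C–O antiperiplanar to the C7a–CH2 bond, and this carbinol centre is erased in the next step.

Step 7
Reactants: 13 tertiary cyclobutyl carbinol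
Product: 17 α-terrecyclene (antipode matching the target), via cyclobutylcarbinyl cation 14 (not isolated), via presilphiperfolanyl cation 15 (not isolated), via terrecyclenyl cation 16 (not isolated)
Conditions: H2SO4 on SiO2 (cat.), benzene, 70 °C
Reagents that add atoms: none
Why: Proposed new method: ionisation gives a caryophyllenyl-type cyclobutylcarbinyl cation whose antiperiplanar, strained C–CH2 bond migrates (4→5 ring expansion; the other cyclobutane bond lies about 60° off the vacant orbital) to the central presilphiperfolanyl cation, after which suprafacial 1,2-shifts of the CHMe carbon, of the CH next to CMe2 (silphinyl stage) and of the CH2, followed by loss of H+, lead to the trisubstituted olefin as the thermodynamic sink, each migrating carbon keeping its configuration so that all four stereocentres derive from 13; the closest known reaction types are the solvolytic caryophyllen-8-yl → presilphiperfolanyl rearrangement, the H2SO4/SiO2 isomerisation of presilphiperfolan-8-ol to α-terrecyclene and the solvolysis of silphin-1-yl mesylate.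

Step 8
Reactants: 17 α-terrecyclene
Product: 20 suberosenone, via allylic hydroperoxide 18 (not isolated), via allylic peracetate 19 (not isolated)
Conditions: O2, tetraphenylporphyrin (cat.), visible light, Ac2O, pyridine, DMAP (cat.), CH2Cl2, 0 °C → rt
Reagents that add atoms: dioxygen O=O
Why: In this Schenck ene reaction with in-situ Kornblum–DeLaMare-type elimination the quaternary carbon geminal to the methyl has no H and shields the substituted alkene carbon, so 1O2 takes a methyl H and bonds to the CH carbon, and the exo-methylene peroxide collapses to the enone without touching a stereocentre.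

Step 9
Reactants: 20 suberosenone (2 equiv)
Product: 23 target, via lithium dienolate 21 (not isolated), via adduct enolate 22 (not isolated)
Conditions: LiHMDS (0.5 equiv), THF, −78 → −30 °C; AcOH, −78 °C
Reagents that add atoms: none
Why: In this Michael addition half of the enone becomes the cross-conjugated α′-enolate, which attacks the unhindered exocyclic CH2 of the other half anti to the neighbouring bridgehead carbon, and kinetic protonation of the hindered adduct enolate from the face of the CH2 bridge leaves the linking CH2 syn to the CHMe carbon, as drawn in the target.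

## Compound list
1 | cyclohex-2-en-1-one | O=C1C=CCCC1 | starting material
2 | dimethylzinc | C[Zn]C | starting material
3 | allyl acetate | C=CCOC(C)=O | starting material
4 | methylzinc enolate of (S)-3-methylcyclohexanone | C[Zn]OC1=C[C@@H](C)CCC1 | intermediate
5 | (2R,3S)-2-allyl-3-methylcyclohexan-1-one | O=C1[C@H](CC=C)[C@@H](C)CCC1 | intermediate
6 | 3-[(1R,2S)-2-methyl-6-oxocyclohexyl]propanal | O=C1[C@H](CCC=O)[C@@H](C)CCC1 | intermediate
7 | (3aR,4S,7aR)-7a-hydroxy-4-methyloctahydro-1H-inden-1-one | O=C1CC[C@@H]2[C@@H](C)CCC[C@]12O | intermediate
8 | chlorosulfite of 7 | O=C1CC[C@@H]2[C@@H](C)CCC[C@]12OS(=O)Cl | intermediate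
9 | (3aR,4S)-4-methyl-2,3,3a,4,5,6-hexahydro-1H-inden-1-one | O=C1CC[C@@H]2[C@@H](C)CCC=C12 | intermediate
10 | isobutene | C=C(C)C | starting material
11 | head-to-tail isobutene photoadduct ketone (trans-6/4, cis-6/5; CH2 on C-7a syn to H-3a, CMe2 on C-7) | O=C1CC[C@@H]2[C@@H](C)CC[C@@H]3C(C)(C)C[C@@]123 | intermediate
12 | methyllithium | [Li]C | starting material
13 | tertiary cyclobutyl carbinol (Me syn to cyclobutane CH2) | C[C@@]1(O)CC[C@@H]2[C@@H](C)CC[C@@H]3C(C)(C)C[C@@]123 | intermediate
14 | cyclobutylcarbinyl (caryophyllenyl-type) cation | C[C+]1CC[C@@H]2[C@@H](C)CC[C@@H]3C(C)(C)C[C@@]123 | intermediate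
15 | central presilphiperfolanyl cation | C[C@]12CC[C@@H]3[C@@H](C)CC[C@@H]([C+]13)C(C)(C)C2 | intermediate
16 | terrecyclenyl cation | C[C+]1CC[C@H]2[C@@H]3CC[C@H](C)[C@]12CC3(C)C | intermediate
17 | α-terrecyclene (antipode matching the target) | CC1=CC[C@H]2[C@@H]3CC[C@H](C)[C@]12CC3(C)C | intermediate
18 | exo-methylene allylic hydroperoxide (OOH on the face of the CH2 bridge) | C=C1[C@@H](OO)C[C@H]2[C@@H]3CC[C@H](C)[C@]12CC3(C)C | intermediate
19 | allylic peracetate of 18 | C=C1[C@@H](OOC(C)=O)C[C@H]2[C@@H]3CC[C@H](C)[C@]12CC3(C)C | intermediate
20 | suberosenone | C=C1C(=O)C[C@H]2[C@@H]3CC[C@H](C)[C@]12CC3(C)C | intermediate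
21 | lithium α′-dienolate of suberosenone | [Li+].C=C1C([O-])=C[C@H]2[C@@H]3CC[C@H](C)[C@]12CC3(C)C | intermediate
22 | lithium enolate of the Michael adduct | [Li+].C=C1C(=O)[C@H](CC2=C([O-])C[C@H]3[C@@H]4CC[C@H](C)[C@]23CC4(C)C)[C@H]2[C@@H]3CC[C@H](C)[C@]12CC3(C)C | intermediate
23 | target | C=C1C(=O)[C@H](C[C@@H]2C(=O)C[C@H]3[C@@H]4CC[C@H](C)[C@]23CC4(C)C)[C@H]2[C@@H]3CC[C@H](C)[C@]12CC3(C)C | target

## Step count and risks
Total step count: 9. Longest linear sequence: 9.

**Risk 1, step 5.** The α-carbon of 9 is fully substituted, so head-to-tail orientation, facial selectivity and trans fusion are all uncertain. The fallback sets out from 9 and returns at 17, building the four-ring by radical and ionic bond formation instead of light.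
- Fe(acac)3/PhSiH3 reductive olefin coupling (MHAT–Giese) of 9 with 2-methylprop-2-en-1-ol places the tertiary radical on the β-carbon by axial attack and gives Giese hydroxy ketone F1.
- TsCl/pyridine gives neopentyl tosylate F2.
- KOt-Bu closes the ring by 4-exo-tet alkylation of the ring-fusion enolate on the face of the tether. This gives cis-fused cyclobutane ketone F3, which has the same quaternary centre as 11 and is epimeric only at the CH next to CMe2.
- MeLi gives epimeric carbinol F4.
- Under the conditions of step 7 the epimeric CH is corrected by reversible proton loss and regain through the tetrasubstituted olefin. The shifts then lead to 17.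

**Risk 2, step 7.** The cascade may leak to other triquinanes, or the wrong cyclobutane bond may migrate.

**Risk 3, step 9.** Oligomerisation is possible because the dimer keeps an exo-methylene enone, and the protonation stereochemistry is not secured. The fallback sets out from 20 and returns at 23, separating the donor and acceptor roles.
- One portion of 20 is converted with LDA/TMSCl into isolated silyl dienol ether F5.
- F5 is added slowly to a second portion of 20 under TiCl4 at −78 °C (Mukaiyama–Michael reaction). The neutral donor cannot be regenerated from the product.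
- A cold aqueous quench protonates the adduct from the open face to give 23.

## Further compounds
F1 | step 5 | Giese hydroxy ketone | O=C1CC[C@@H]2[C@@H](C)CC[C@@H](C(C)(C)CO)[C@H]12
F2 | step 5 | neopentyl tosylate | O=C1CC[C@@H]2[C@@H](C)CC[C@@H](C(C)(C)COS(=O)(=O)c3ccc(C)cc3)[C@H]12
F3 | step 5 | cis-fused cyclobutane ketone | O=C1CC[C@@H]2[C@@H](C)CC[C@H]3C(C)(C)C[C@@]123
F4 | step 5 | epimeric carbinol | C[C@@]1(O)CC[C@@H]2[C@@H](C)CC[C@H]3C(C)(C)C[C@@]123
F5 | step 9 | silyl dienol ether | C=C1C(O[Si](C)(C)C)=C[C@H]2[C@@H]3CC[C@H](C)[C@]12CC3(C)C
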